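**Retrosynthetic overview**

1. Decalin numbering used below: ring A = C1–C2–C3(=O)–C4(Me2)–C5–C10(Me); ring B = C5=C6(OH)–C7(=O)–C8(Me)=C9–C10; C9 carries the CH2CH2 link to the oxepane-fused cyclohexane (left half).
2. Endgame: one global oxidation gives the C6/C7 diosphenol, the C3 ketone and the oxepanone; the C9–CH2 bond comes from adding a left-half alkyllithium to a C9 ketone, followed by oxidative 1,3-transposition to the C7 enone.
3. Key disconnection: C5–C10 and C7–C8 are cut together; ring A and then ring B close in one flask from an enal that hangs on a 3,4-dihydro-2H-pyran.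
4. Enabling feature: C3 bears oxygen and lies 1,4 to C10 across ring A, and C9 is a carbonyl carbon at the annulation stage. Joining O3 to C9 as a cyclic enol ether (ring O–C9=C10–C1–C2–C3) makes C10 nucleophilic and lets the C4–C5 bridge reach C10 only on the face of the C3 substituent, so a temporary C3 carbinol (later the C3 ketone) sets quaternary C10; C9/C7 form the 1,5-dicarbonyl pair for the aldol closure of ring B.
5. Left half: oxepane and cyclohexane rings form together by an epoxide-opening oxa/carbacyclisation of a geranyl-derived diepoxy enol silane; the axial ring methyl follows from methylenation and hydrogenation. Ring order: oxepane + cyclohexane (left); ring A, then ring B (right); union last.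

Key step: step 6

Remarks on the chemistry:
- The configuration at C5 (C4a of 12) and at the hydroxyl-bearing centres made in steps 16 and 18 is without consequence, because these carbons are sp2 in the target; where a SMILES leaves a centre or an enamine geometry open, a mixture is meant.
- Enolates and ylides that are generated and consumed in the same operation are given under Conditions and are not numbered.
- Both enantiomers of the fructose-derived ketone catalyst of the Shi epoxidation are taken as commercially available; the L-fructose-derived one is needed.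
- The valine enantiomer in step 2 is chosen to deliver the 3R carbinol; N-tosyl-L-valine is expected to do so.

**Right half (steps 1–7)**

Step 1
Reactants: 1 pentan-3-one; 2 prop-2-enal (acrolein)
Product: 4 4-methyl-5-oxoheptanal, via enamine 3 (not isolated)
Conditions: pyrrolidine (1.1 equiv), TsOH·H2O (cat.), PhH, reflux, −H2O; then 2, MeCN, 0 → 23 °C; then AcOH–NaOAc–H2O, 23 °C
Reagents that add atoms: water, O
Why: Stork enamine Michael addition of the symmetrical ketone to acrolein followed by hydrolysis should give the 1,5-keto aldehyde; the new centre is racemic and becomes sp2 again in step 3.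

Step 2
Reactants: 4 4-methyl-5-oxoheptanal; 5 1-methoxy-2-methyl-1-(trimethylsilyloxy)prop-1-ene
Product: 6 methyl (3R)-3-hydroxy-2,2,6-trimethyl-7-oxononanoate
Conditions: N-tosyl-L-valine (1.0 equiv), BH3·THF (1.0 equiv), CH2Cl2, 0 → 23 °C; then 4 and 5, −78 °C; aq. HCl–THF work-up
Reagents that add atoms: none
Why: Enantioselective Mukaiyama aldol addition promoted by the valine-derived oxazaborolidinone; the aldehyde reacts in preference to the ketone and the promoter shields one aldehyde face, which sets the 3R carbinol.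

Step 3
Reactants: 6 methyl (3R)-3-hydroxy-2,2,6-trimethyl-7-oxononanoate
Product: 7 methyl 2-[(2R)-6-ethyl-5-methyl-3,4-dihydro-2H-pyran-2-yl]-2-methylpropanoate
Conditions: pyridinium p-toluenesulfonate (5 mol%), PhH, reflux, Dean–Stark
Reagents that add atoms: none
Why: Acid-catalysed cyclodehydration of the δ-hydroxy ketone through its hemiketal should give the more substituted endocyclic enol ether; the carbinol centre is untouched and the racemic methyl-bearing centre is erased.

Step 4
Reactants: 7 methyl 2-[(2R)-6-ethyl-5-methyl-3,4-dihydro-2H-pyran-2-yl]-2-methylpropanoate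
Product: 8 2-[(2R)-6-ethyl-5-methyl-3,4-dihydro-2H-pyran-2-yl]-2-methylpropanal
Conditions: i-Bu2AlH (1.1 equiv), CH2Cl2, −78 °C; aq. KNaC4H4O6
Reagents that add atoms: none
Why: Partial reduction of the hindered ester; the aluminium hemiacetal, chelated by the ring oxygen, should persist until work-up, and the enol ether is inert to the hydride.

Step 5
Reactants: 8 2-[(2R)-6-ethyl-5-methyl-3,4-dihydro-2H-pyran-2-yl]-2-methylpropanal
Product: 9 (2E)-4-[(2R)-6-ethyl-5-methyl-3,4-dihydro-2H-pyran-2-yl]-4-methylpent-2-enal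
Conditions: Ph3P=CHCHO, PhMe, 90 °C
Reagents that add atoms: (triphenylphosphoranylidene)acetaldehyde, O=CC=P(c1ccccc1)(c1ccccc1)c1ccccc1
Why: Wittig olefination with a stabilised ylide should give the E-enal; the aldehyde has no α-hydrogen, so neither enolisation nor epimerisation can interfere.

Step 6
Reactants: 9 (2E)-4-[(2R)-6-ethyl-5-methyl-3,4-dihydro-2H-pyran-2-yl]-4-methylpent-2-enal
Product: 12 (4aR,6R,8aS)-6-hydroxy-2,5,5,8a-tetramethyl-4a,5,6,7,8,8a-hexahydronaphthalen-1(4H)-one, via cage ketal 10 (not isolated), via keto aldehyde 11 (not isolated)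
Conditions: Sc(OTf)3 (10 mol%), CH2Cl2, −40 → 0 °C (anhydrous); then THF–H2O (10:1), TsOH·H2O (0.3 equiv), 50 °C, same flask
Reagents that add atoms: water, O
Why: Proposed new method: Sc(OTf)3 activates the enal and the enol ether carbon C10 adds to C5 (Mukaiyama–Michael addition, the stepwise form of an inverse-electron-demand oxa-Diels–Alder reaction between an enal and an enol ether, which is the closest known reaction type), the C9 oxocarbenium ion being trapped by the enolate oxygen as cage ketal 10; the added aqueous acid opens 10 to keto aldehyde 11, whose C8 enol adds to the C7 aldehyde and loses water (intramolecular aldol condensation of a 1,5-dicarbonyl compound, as in the second half of a Robinson annulation). Ring A closes by 6-exo-trig attack of the enol ether on the tethered acceptor, which bridges the dihydropyran to a 2-oxabicyclo[2.2.2]octane, and ring B closes by a 6-(enolendo)-exo-trig aldol addition. The quaternary centre C10 is controlled by the C3–O–C9 tether: the C4–C5 bridge can reach C10 only on the pyran face that carries it, so the 3R carbinol of step 2 is relayed to C10 by geometry and not by a reagent. C5 is expected cis to C9 from the compact, cycloaddition-like approach, and its configuration does not matter because C5 becomes sp2 in step 20. The step needs C–C bond formation at C10 before the enol ether is hydrolysed (secured by the anhydrous first stage) and aldolisation through C8 only (C10 is quaternary, and the aldehyde enol could only close a four-membered ring).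

Step 7
Reactants: 12 (4aR,6R,8aS)-6-hydroxy-2,5,5,8a-tetramethyl-4a,5,6,7,8,8a-hexahydronaphthalen-1(4H)-one
Product: 13 (4aR,6R,8aS)-6-{[tert-butyl(dimethyl)silyl]oxy}-2,5,5,8a-tetramethyl-4a,5,6,7,8,8a-hexahydronaphthalen-1(4H)-one
Conditions: TBSOTf, 2,6-lutidine, CH2Cl2, −78 → 0 °C
Reagents that add atoms: tert-butyldimethylsilyl trifluoromethanesulfonate, CC(C)(C)[Si](C)(C)OS(=O)(=O)C(F)(F)F
Why: Silylation of the hindered secondary alcohol with the silyl triflate masks the future C3 ketone during the organolithium addition and the enolate oxidation.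

**Left half (steps 8–15)**

Step 8
Reactants: 14 dimethyl (2-oxopropyl)phosphonate; 15 (2E)-1-bromo-3,7-dimethylocta-2,6-diene (geranyl bromide)
Product: 16 dimethyl [(5E)-6,10-dimethyl-2-oxoundeca-5,9-dien-1-yl]phosphonate
Conditions: NaH, THF, 0 °C; n-BuLi, 0 °C; then 15, 0 → 23 °C; aq. NH4Cl
Reagents that add atoms: none
Why: The β-keto phosphonate dianion should be alkylated at its terminal (more reactive) carbanion by SN2 displacement of the allylic bromide, with the E alkene retained.

Step 9
Reactants: 16 dimethyl [(5E)-6,10-dimethyl-2-oxoundeca-5,9-dien-1-yl]phosphonate; 17 (benzyloxy)acetaldehyde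
Product: 18 (2E,7E)-1-(benzyloxy)-8,12-dimethyltrideca-2,7,11-trien-4-one
Conditions: LiCl, DBU, MeCN, 23 °C
Reagents that add atoms: none
Why: Horner–Wadsworth–Emmons olefination under mild LiCl/amine conditions should give the E-enone without isomerising the γ-alkoxy enone.

Step 10
Reactants: 18 (2E,7E)-1-(benzyloxy)-8,12-dimethyltrideca-2,7,11-trien-4-one
Product: 19 (2E)-1-(benzyloxy)-6-[(2S,3S)-3-{2-[(2S)-3,3-dimethyloxiran-2-yl]ethyl}-3-methyloxiran-2-yl]hex-2-en-4-one
Conditions: L-fructose-derived Shi ketone (1,2:4,5-di-O-isopropylidene-β-L-erythro-2,3-hexodiulo-2,6-pyranose, 0.6 equiv), KHSO5 (as 2KHSO5·KHSO4·K2SO4), K2CO3, Bu4NHSO4, MeCN–(MeO)2CH2, aq. Na2B4O7/Na2EDTA buffer, 0 °C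
Reagents that add atoms: potassium peroxymonosulfate, [K+].[O-]S(=O)(=O)OO
Why: Shi asymmetric epoxidation should oxidise the two electron-rich trisubstituted alkenes and leave the electron-poor enone alkene; the chiral dioxirane sets the 2S,3S and 2S oxirane centres.

Step 11
Reactants: 19 (2E)-1-(benzyloxy)-6-[(2S,3S)-3-{2-[(2S)-3,3-dimethyloxiran-2-yl]ethyl}-3-methyloxiran-2-yl]hex-2-en-4-one
Product: 20 tert-butyl{[(3Z)-6-(benzyloxy)-1-[(2S,3S)-3-{2-[(2S)-3,3-dimethyloxiran-2-yl]ethyl}-3-methyloxiran-2-yl]hex-3-en-3-yl]oxy}dimethylsilane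
Conditions: t-BuMe2SiH (1.5 equiv), RhCl(PPh3)3 (2 mol%), THF, 50 °C
Reagents that add atoms: tert-butyldimethylsilane, C[SiH](C)C(C)(C)C
Why: Rhodium-catalysed 1,4-hydrosilylation of the s-cis enone should give the regiodefined Z silyl enol ether, which fixes the nucleophilic carbon for the next step; epoxides and the benzyl ether are inert.

Step 12
Reactants: 20 tert-butyl{[(3Z)-6-(benzyloxy)-1-[(2S,3S)-3-{2-[(2S)-3,3-dimethyloxiran-2-yl]ethyl}-3-methyloxiran-2-yl]hex-3-en-3-yl]oxy}dimethylsilane
Product: 21 (3S,5aS,6S,9aS)-6-[2-(benzyloxy)ethyl]-3-{[tert-butyl(dimethyl)silyl]oxy}-2,2,5a-trimethyl-3,4,5,5a,6,8,9,9a-octahydro-1-benzoxepin-7(2H)-one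
Conditions: TBSOTf (0.3 equiv), 2,6-di-tert-butyl-4-methylpyridine (0.5 equiv), CH2Cl2, −78 °C; Et3N quench; then DBU (0.2 equiv), CH2Cl2, 23 °C
Reagents that add atoms: none
Why: Epoxide-opening oxa/carbacyclisation cascade: the silylated terminal epoxide is opened at its tertiary carbon by the internal epoxide oxygen (oxepane, 7-endo) and the resulting epoxonium ion is opened at its tertiary carbon with inversion by the enol silane through a chair transition state, which should give the trans-fused rings with C9a and C3 retained from the epoxides, C5a inverted, and C6 equilibrated by DBU to the equatorial epimer.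

Step 13
Reactants: 21 (3S,5aS,6S,9aS)-6-[2-(benzyloxy)ethyl]-3-{[tert-butyl(dimethyl)silyl]oxy}-2,2,5a-trimethyl-3,4,5,5a,6,8,9,9a-octahydro-1-benzoxepin-7(2H)-one
Product: 22 tert-butyl{[(3S,5aS,6R,9aS)-6-[2-(benzyloxy)ethyl]-2,2,5a-trimethyl-7-methylidenedecahydro-1-benzoxepin-3-yl]oxy}dimethylsilane
Conditions: Ph3PCH3Br, KOt-Bu, PhMe, 80 °C
Reagents that add atoms: methyltriphenylphosphonium bromide, C[P+](c1ccccc1)(c1ccccc1)c1ccccc1.[Br-]
Why: Wittig methylenation of the hindered ring ketone; any base-induced epimerisation at C6 only returns the favoured equatorial side chain.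

Step 14
Reactants: 22 tert-butyl{[(3S,5aS,6R,9aS)-6-[2-(benzyloxy)ethyl]-2,2,5a-trimethyl-7-methylidenedecahydro-1-benzoxepin-3-yl]oxy}dimethylsilane
Product: 24 2-[(3S,5aS,6R,7R,9aS)-3-{[tert-butyl(dimethyl)silyl]oxy}-2,2,5a,7-tetramethyldecahydro-1-benzoxepin-6-yl]ethan-1-ol, via saturated benzyl ether 23 (not isolated)
Conditions: H2 (1 atm), PtO2, EtOAc, 23 °C; then Pd(OH)2/C, H2 (1 atm), same flask
Reagents that add atoms: none
Why: Heterogeneous hydrogenation of the exocyclic alkene should deliver hydrogen to the face opposite the axial C5a methyl group (1,3 to C7), which gives the axial C7 methyl cis to it, and hydrogenolysis then frees the primary alcohol; PtO2 is used first because it causes little double-bond migration.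

Step 15
Reactants: 24 2-[(3S,5aS,6R,7R,9aS)-3-{[tert-butyl(dimethyl)silyl]oxy}-2,2,5a,7-tetramethyldecahydro-1-benzoxepin-6-yl]ethan-1-ol
Product: 25 tert-butyl{[(3S,5aS,6R,7R,9aS)-6-(2-iodoethyl)-2,2,5a,7-tetramethyldecahydro-1-benzoxepin-3-yl]oxy}dimethylsilane
Conditions: I2, PPh3, imidazole, CH2Cl2, 0 → 23 °C
Reagents that add atoms: iodine, II
Why: Appel-type iodination of the unhindered primary alcohol; the hindered secondary silyl ether is untouched.

**Union and endgame (steps 16–20)**

Step 16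
Reactants: 25 tert-butyl{[(3S,5aS,6R,7R,9aS)-6-(2-iodoethyl)-2,2,5a,7-tetramethyldecahydro-1-benzoxepin-3-yl]oxy}dimethylsilane; 13 (4aR,6R,8aS)-6-{[tert-butyl(dimethyl)silyl]oxy}-2,5,5,8a-tetramethyl-4a,5,6,7,8,8a-hexahydronaphthalen-1(4H)-one
Product: 27 tertiary allylic alcohol at C9 (both carbinol epimers), via alkyllithium 26 (not isolated)
Conditions: t-BuLi (2.1 equiv), Et2O–pentane, −78 °C; then 13 in THF, −78 → −40 °C; aq. NH4Cl
Reagents that add atoms: none
Why: Iodine–lithium exchange and 1,2-addition of the primary alkyllithium to the enone carbonyl, which has no α'-hydrogen to lose; the new carbinol centre is removed in step 17.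

Step 17
Reactants: 27 tertiary allylic alcohol at C9
Product: 28 transposed enone (C7 ketone, C8=C9 alkene bearing the left-half chain, C5–H cis to the C10 methyl, two silyl ethers)
Conditions: pyridinium chlorochromate (C5H5NH)[CrO3Cl] (4 equiv), CH2Cl2, 23 °C
Reagents that add atoms: pyridinium chlorochromate, [O-][Cr](=O)(=O)Cl.c1cc[nH+]cc1
Why: Babler–Dauben oxidative transposition: the chromate ester of the tertiary allylic alcohol rearranges 1,3 and is oxidised, which should give the tetrasubstituted C8=C9 enone with the carbonyl at C7.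

Step 18
Reactants: 28 transposed enone
Product: 29 C6-hydroxy enone (acyloin, both C6 epimers)
Conditions: NaN(SiMe3)2, THF, −78 °C; then 2-(phenylsulfonyl)-3-phenyloxaziridine, −78 °C; aq. NH4Cl
Reagents that add atoms: 2-(phenylsulfonyl)-3-phenyloxaziridine, O=S(=O)(N1OC1c1ccccc1)c1ccccc1
Why: Kinetic deprotonation of the enone at the α' methylene C6 and oxygen transfer from the N-sulfonyloxaziridine to the cross-conjugated enolate; no other carbonyl is present, and the new centre is oxidised in step 20.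

Step 19
Reactants: 29 C6-hydroxy enone
Product: 30 triol (free hydroxyls at C3, at C6 and on the oxepane)
Conditions: HF·pyridine, THF–pyridine, 0 → 40 °C
Reagents that add atoms: none
Why: Acidic fluoride cleaves both hindered secondary silyl ethers without the base-induced ketol shift that a basic fluoride source could cause.

Step 20
Reactants: 30 triol
Product: 32 sodwanone B, via triketone 31 (not isolated)
Conditions: Dess–Martin periodinane (5 equiv), NaHCO3, CH2Cl2, 23 °C; then Et3N (cat.), 23 °C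
Reagents that add atoms: none
Why: Dess–Martin oxidation of the three secondary alcohols gives the oxepanone, the C3 ketone and the C6/C7 diketone, which should enolise towards C5 (its only α-hydrogen) to the conjugated diosphenol of the target.

**Compound list**

1 | pentan-3-one | CCC(=O)CC | starting material
2 | prop-2-enal (acrolein) | C=CC=O | starting material
3 | 1-(pent-2-en-3-yl)pyrrolidine (enamine, geometry open) | CC=C(CC)N1CCCC1 | intermediate
4 | 4-methyl-5-oxoheptanal (racemic) | CCC(=O)C(C)CCC=O | intermediate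
5 | 1-methoxy-2-methyl-1-(trimethylsilyloxy)prop-1-ene | COC(O[Si](C)(C)C)=C(C)C | starting material
6 | methyl (3R)-3-hydroxy-2,2,6-trimethyl-7-oxononanoate (both C6 epimers) | CCC(=O)C(C)CC[C@@H](O)C(C)(C)C(=O)OC | intermediate
7 | methyl 2-[(2R)-6-ethyl-5-methyl-3,4-dihydro-2H-pyran-2-yl]-2-methylpropanoate | CCC1=C(C)CC[C@@H](O1)C(C)(C)C(=O)OC | intermediate
8 | 2-[(2R)-6-ethyl-5-methyl-3,4-dihydro-2H-pyran-2-yl]-2-methylpropanal | CCC1=C(C)CC[C@@H](O1)C(C)(C)C=O | intermediate
9 | (2E)-4-[(2R)-6-ethyl-5-methyl-3,4-dihydro-2H-pyran-2-yl]-4-methylpent-2-enal | CCC1=C(C)CC[C@@H](O1)C(C)(C)/C=C/C=O | intermediate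
10 | cage ketal (formal intramolecular oxa-Diels–Alder adduct of 9; C5–C10 and O–C9 bonds formed) | CC[C@]12OC=C[C@@H]3C(C)(C)[C@@H](CC[C@]23C)O1 | intermediate
11 | 2-[(1R,2S,5R)-5-hydroxy-2,6,6-trimethyl-2-propanoylcyclohexyl]acetaldehyde | CCC(=O)[C@@]1(C)CC[C@@H](O)C(C)(C)[C@H]1CC=O | intermediate
12 | (4aR,6R,8aS)-6-hydroxy-2,5,5,8a-tetramethyl-4a,5,6,7,8,8a-hexahydronaphthalen-1(4H)-one | CC1=CC[C@@H]2C(C)(C)[C@H](O)CC[C@]2(C)C1=O | intermediate
13 | (4aR,6R,8aS)-6-{[tert-butyl(dimethyl)silyl]oxy}-2,5,5,8a-tetramethyl-4a,5,6,7,8,8a-hexahydronaphthalen-1(4H)-one | CC1=CC[C@@H]2C(C)(C)[C@H](O[Si](C)(C)C(C)(C)C)CC[C@]2(C)C1=O | intermediate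
14 | dimethyl (2-oxopropyl)phosphonate | COP(=O)(CC(C)=O)OC | starting material
15 | (2E)-1-bromo-3,7-dimethylocta-2,6-diene (geranyl bromide) | CC(C)=CCC/C(C)=C/CBr | starting material
16 | dimethyl [(5E)-6,10-dimethyl-2-oxoundeca-5,9-dien-1-yl]phosphonate | COP(=O)(CC(=O)CC/C=C(\C)CCC=C(C)C)OC | intermediate
17 | (benzyloxy)acetaldehyde | O=CCOCc1ccccc1 | starting material
18 | (2E,7E)-1-(benzyloxy)-8,12-dimethyltrideca-2,7,11-trien-4-one | O=C(/C=C/COCc1ccccc1)CC/C=C(\C)CCC=C(C)C | intermediate
19 | (2E)-1-(benzyloxy)-6-[(2S,3S)-3-{2-[(2S)-3,3-dimethyloxiran-2-yl]ethyl}-3-methyloxiran-2-yl]hex-2-en-4-one | O=C(/C=C/COCc1ccccc1)CC[C@@H]1O[C@@]1(C)CC[C@@H]1OC1(C)C | intermediate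
20 | tert-butyl{[(3Z)-6-(benzyloxy)-1-[(2S,3S)-3-{2-[(2S)-3,3-dimethyloxiran-2-yl]ethyl}-3-methyloxiran-2-yl]hex-3-en-3-yl]oxy}dimethylsilane | CC(C)(C)[Si](C)(C)O/C(CC[C@@H]1O[C@@]1(C)CC[C@@H]1OC1(C)C)=C\CCOCc1ccccc1 | intermediate
21 | (3S,5aS,6S,9aS)-6-[2-(benzyloxy)ethyl]-3-{[tert-butyl(dimethyl)silyl]oxy}-2,2,5a-trimethyl-3,4,5,5a,6,8,9,9a-octahydro-1-benzoxepin-7(2H)-one | O(Cc1ccccc1)CC[C@@H]2C(=O)CC[C@@H]3OC(C)(C)[C@@H](O[Si](C)(C)C(C)(C)C)CC[C@]32C | intermediate
22 | tert-butyl{[(3S,5aS,6R,9aS)-6-[2-(benzyloxy)ethyl]-2,2,5a-trimethyl-7-methylidenedecahydro-1-benzoxepin-3-yl]oxy}dimethylsilane | O(Cc1ccccc1)CC[C@@H]2C(=C)CC[C@@H]3OC(C)(C)[C@@H](O[Si](C)(C)C(C)(C)C)CC[C@]32C | intermediate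
23 | tert-butyl{[(3S,5aS,6R,7R,9aS)-6-[2-(benzyloxy)ethyl]-2,2,5a,7-tetramethyldecahydro-1-benzoxepin-3-yl]oxy}dimethylsilane | O(Cc1ccccc1)CC[C@@H]2[C@H](C)CC[C@@H]3OC(C)(C)[C@@H](O[Si](C)(C)C(C)(C)C)CC[C@]32C | intermediate
24 | 2-[(3S,5aS,6R,7R,9aS)-3-{[tert-butyl(dimethyl)silyl]oxy}-2,2,5a,7-tetramethyldecahydro-1-benzoxepin-6-yl]ethan-1-ol | OCC[C@@H]2[C@H](C)CC[C@@H]3OC(C)(C)[C@@H](O[Si](C)(C)C(C)(C)C)CC[C@]32C | intermediate
25 | tert-butyl{[(3S,5aS,6R,7R,9aS)-6-(2-iodoethyl)-2,2,5a,7-tetramethyldecahydro-1-benzoxepin-3-yl]oxy}dimethylsilane | ICC[C@@H]2[C@H](C)CC[C@@H]3OC(C)(C)[C@@H](O[Si](C)(C)C(C)(C)C)CC[C@]32C | intermediate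
26 | 2-lithioethyl analogue of 25 (alkyllithium) | [Li]CC[C@@H]2[C@H](C)CC[C@@H]3OC(C)(C)[C@@H](O[Si](C)(C)C(C)(C)C)CC[C@]32C | intermediate
27 | tertiary allylic alcohol: 13 with the left-half CH2CH2 chain added at its C1 carbonyl (decalin C9), carbinol centre open | CC1=CC[C@@H]2C(C)(C)[C@H](O[Si](C)(C)C(C)(C)C)CC[C@]2(C)C1(O)CC[C@@H]3[C@H](C)CC[C@@H]4OC(C)(C)[C@@H](O[Si](C)(C)C(C)(C)C)CC[C@]43C | intermediate
28 | transposed enone: C7 ketone, C8(Me)=C9(chain), C5–H cis to C10–Me, silyl ethers at C3 and on the oxepane | CC1=C(CC[C@@H]3[C@H](C)CC[C@@H]4OC(C)(C)[C@@H](O[Si](C)(C)C(C)(C)C)CC[C@]43C)[C@@]2(C)CC[C@@H](O[Si](C)(C)C(C)(C)C)C(C)(C)[C@H]2CC1=O | intermediate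
29 | C6-hydroxy derivative of 28 (acyloin, C6 open) | CC1=C(CC[C@@H]3[C@H](C)CC[C@@H]4OC(C)(C)[C@@H](O[Si](C)(C)C(C)(C)C)CC[C@]43C)[C@@]2(C)CC[C@@H](O[Si](C)(C)C(C)(C)C)C(C)(C)[C@H]2C(O)C1=O | intermediate
30 | triol: 29 with both silyl ethers cleaved | CC1=C(CC[C@@H]3[C@H](C)CC[C@@H]4OC(C)(C)[C@@H](O)CC[C@]43C)[C@@]2(C)CC[C@@H](O)C(C)(C)[C@H]2C(O)C1=O | intermediate
31 | triketone (C6,C7-diketo tautomer of the target) | CC1=C(CC[C@@H]3[C@H](C)CC[C@@H]4OC(C)(C)C(=O)CC[C@]43C)[C@@]2(C)CCC(=O)C(C)(C)[C@H]2C(=O)C1=O | intermediate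
32 | sodwanone B | CC1=C(CC[C@@H]2[C@H](C)CC[C@@H]3OC(C)(C)C(=O)CC[C@]32C)[C@@]2(C)CCC(=O)C(C)(C)C2=C(O)C1=O | target

**Step count and risks**

Total steps: 20. Longest linear sequence: 13 steps (steps 8–15, then 16–20); the right half needs 7 steps before the union.

Steps most likely to fail:

1. Step 6 (Proposed new method). What may go wrong: protonation or hydrolysis of the enol ether before the C–C bond forms, so that ring A closes through the free ketone enol without facial control; or reversible addition of the freed C3 hydroxyl to the product enone, which would stall the aldol stage.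

2. Step 12. What may go wrong: exo-mode opening of the epoxonium ion (tetrahydrofuran or tetrahydropyran instead of oxepane), or attack of the enol silane on an epoxide before the oxygen relay, so that the two rings do not form together. Fallback (stepwise ring formation; sets out from 14, comes back at 21): Sharpless asymmetric epoxidation of commercial geraniol (Ti(Oi-Pr)4, L-(+)-diethyl tartrate, t-BuOOH) gives the epoxy alcohol F1, and tosylation gives the tosylate F2; the dianion of 14 is alkylated by F2 to the epoxy keto phosphonate F3; olefination with 17 as in step 9 gives the epoxy enone F4; hydrosilylation as in step 11 gives the enol silane F5; MeAlCl2-promoted epoxide-opening carbocyclisation (CH2Cl2, −78 °C) gives the hydroxy ketone F6; Shi epoxidation of the remaining alkene gives the epoxy alcohol F7; acid-catalysed (camphorsulfonic acid) 7-endo opening at the tertiary epoxide carbon gives the oxepanol F8; silylation (TBSOTf, 2,6-lutidine) gives 21.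

3. Step 14. What may go wrong: hydrogen delivery to the wrong face of the exocyclic alkene, or migration of the double bond into the ring before reduction, which would give the equatorial methyl epimer or an unreactive tetrasubstituted alkene. Fallback (sets out from 22, comes back at 23): hydroboration with the bulky 9-BBN from the face opposite the axial C5a methyl, then NaOH/H2O2, gives the axial hydroxymethyl compound F9; TsCl/pyridine gives the tosylate F10; LiBHEt3 reduces it to the methyl compound 23, which is debenzylated (H2, Pd(OH)2/C) to 24.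

**Further compounds**

F1 | step 12 | [(2S,3S)-3-methyl-3-(4-methylpent-3-en-1-yl)oxiran-2-yl]methanol | OC[C@@H]1O[C@@]1(C)CCC=C(C)C
F2 | step 12 | [(2S,3S)-3-methyl-3-(4-methylpent-3-en-1-yl)oxiran-2-yl]methyl 4-methylbenzenesulfonate | Cc1ccc(cc1)S(=O)(=O)OC[C@@H]1O[C@@]1(C)CCC=C(C)C
F3 | step 12 | dimethyl {4-[(2S,3S)-3-methyl-3-(4-methylpent-3-en-1-yl)oxiran-2-yl]-2-oxobutyl}phosphonate | COP(=O)(CC(=O)CC[C@@H]1O[C@@]1(C)CCC=C(C)C)OC
F4 | step 12 | (2E)-1-(benzyloxy)-6-[(2S,3S)-3-methyl-3-(4-methylpent-3-en-1-yl)oxiran-2-yl]hex-2-en-4-one | O=C(/C=C/COCc1ccccc1)CC[C@@H]1O[C@@]1(C)CCC=C(C)C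
F5 | step 12 | tert-butyl{[(3Z)-6-(benzyloxy)-1-[(2S,3S)-3-methyl-3-(4-methylpent-3-en-1-yl)oxiran-2-yl]hex-3-en-3-yl]oxy}dimethylsilane | CC(C)(C)[Si](C)(C)O/C(CC[C@@H]1O[C@@]1(C)CCC=C(C)C)=C\CCOCc1ccccc1
F6 | step 12 | (2S,3S,4S)-2-[2-(benzyloxy)ethyl]-4-hydroxy-3-methyl-3-(4-methylpent-3-en-1-yl)cyclohexan-1-one | O(Cc1ccccc1)CC[C@@H]1C(=O)CC[C@H](O)[C@@]1(C)CCC=C(C)C
F7 | step 12 | (2S,3S,4S)-2-[2-(benzyloxy)ethyl]-3-{2-[(2S)-3,3-dimethyloxiran-2-yl]ethyl}-4-hydroxy-3-methylcyclohexan-1-one | O(Cc1ccccc1)CC[C@@H]1C(=O)CC[C@H](O)[C@@]1(C)CC[C@@H]2OC2(C)C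
F8 | step 12 | (3S,5aS,6S,9aS)-6-[2-(benzyloxy)ethyl]-3-hydroxy-2,2,5a-trimethyl-3,4,5,5a,6,8,9,9a-octahydro-1-benzoxepin-7(2H)-one | O(Cc1ccccc1)CC[C@@H]2C(=O)CC[C@@H]3OC(C)(C)[C@@H](O)CC[C@]32C
F9 | step 14 | {(3S,5aS,6R,7R,9aS)-6-[2-(benzyloxy)ethyl]-3-{[tert-butyl(dimethyl)silyl]oxy}-2,2,5a-trimethyldecahydro-1-benzoxepin-7-yl}methanol | O(Cc1ccccc1)CC[C@@H]2[C@H](CO)CC[C@@H]3OC(C)(C)[C@@H](O[Si](C)(C)C(C)(C)C)CC[C@]32C
F10 | step 14 | {(3S,5aS,6R,7R,9aS)-6-[2-(benzyloxy)ethyl]-3-{[tert-butyl(dimethyl)silyl]oxy}-2,2,5a-trimethyldecahydro-1-benzoxepin-7-yl}methyl 4-methylbenzenesulfonate | O(Cc1ccccc1)CC[C@@H]2[C@H](COS(=O)(=O)c1ccc(C)cc1)CC[C@@H]3OC(C)(C)[C@@H](O[Si](C)(C)C(C)(C)C)CC[C@]32C
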